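**Plan**

1. Retrosynthetic cuts: the C5–O ester bond together with the C1–O bond (both from one α-epoxide of a 1-acylcycloheptene opened by the acid); the lactone C12–O bond and the C12 oxidation level (back to an isopropenyl group); C2–C3 (propenyllithium plus aldehyde); C1–C2 (Wittig carbon); and finally C5 is excised from between C1 and C6, leaving the six-membered ring of (S)-carvone.
2. Enabling feature: in the seven-membered carbocycle the three contiguous oxygenated carbons C1, C5 and C6 lie next to the methyl-bearing C10. This is the footprint of a cyclohept-2-enone C1(=O)–C5=C6, i.e. carvone's carbonyl carbon (C1), its methyl carbon (C10) and its isopropenyl carbon (C7) with one CH2 (C5) inserted into the C1–C6 ring bond.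
3. Forward order: carvone six-membered ring → silyloxybicyclo[4.1.0]heptane → seven-membered enone (ring expansion) → 5,6-epoxide → Wittig/hydrolysis (C2, C1=C5, 6-OH) → 1,5-epoxide → propenyl addition and oxidation → epoxide opening by the acid (ester) → lactone ring last → desilylation.
4. Stereochemistry: C7 from (S)-carvone; C9 by hydroxyl-directed epoxidation of cis-carveol; C10 by equilibration to the equatorial methyl; C6 by epoxidation anti to C7; C1 and C5 by 6-OH-directed epoxidation followed by anti opening; the acyl stereocentre from (R)-2-methylbutanoic acid; the E-alkene from (E)-1-bromopropene.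

Key step: step 8

Remark on the chemistry: locants follow the seco-guaiane skeleton of the target (carbocycle C1, C5, C6, C7, C8, C9, C10; side chain C2(=O)–C3=C4–C15 on C1; lactone carbons C11, C12, C13 on C7; C14 = methyl on C10), α is the ring face of the C14 methyl and β the face of the C7–C11 bond, and commercial (E)-1-bromoprop-1-ene and (R)-2-methylbutanoic acid are assumed to be isomerically pure.

**Route**

Step 1
Reactants: 1 (S)-(+)-carvone
Product: 2 (1S,5S)-cis-carveol
Conditions: NaBH4, CeCl3·7H2O, MeOH, 0 °C
Reagents that add atoms: none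
Why: Luche reduction; CeCl3-assisted 1,2-hydride addition to the enone should give the allylic alcohol with OH cis to the isopropenyl group, the usual outcome for carvone.

Step 2
Reactants: 2 cis-carveol
Product: 3 syn-epoxy alcohol
Conditions: VO(acac)2 (cat.), t-BuOOH, CH2Cl2, 0 °C to rt
Reagents that add atoms: tert-butyl hydroperoxide, CC(C)(C)OO
Why: Hydroxyl-directed epoxidation; the vanadium alkoxide-bound peroxide should deliver oxygen to the ring alkene on the face of the OH group, which sets the future C9–O bond cis to the C7 isopropenyl group and leaves the non-allylic isopropenyl alkene alone.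

Step 3
Reactants: 3 syn-epoxy alcohol
Product: 4 cis-epoxy ketone
Conditions: Dess–Martin periodinane, CH2Cl2, 0 °C to rt
Reagents that add atoms: none
Why: Dess–Martin oxidation of the secondary alcohol under near-neutral conditions should leave epoxide and alkene intact; no stereocentre is formed.

Step 4
Reactants: 4 cis-epoxy ketone
Product: 5 β-hydroxy ketone (both C10 epimers)
Conditions: SmI2 (2.2 equiv), THF/MeOH, −78 °C
Reagents that add atoms: none
Why: Reductive opening of an α,β-epoxy ketone by SmI2 (ketyl, Cα–O cleavage, enolate protonation) should keep the C9–O configuration; the methyl-bearing centre forms unselectively and is corrected in step 5.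

Step 5
Reactants: 5 β-hydroxy ketone
Product: 7 all-equatorial silyloxy ketone, via silyl ether epimer mixture 6 (not isolated)
Conditions: TBSCl, imidazole, DMF, rt; aqueous work-up; then DBU (cat.), PhMe, 40 °C
Reagents that add atoms: tert-butyldimethylsilyl chloride, CC(C)(C)[Si](C)(C)Cl
Why: Silyl ether formation followed by base-mediated α-epimerisation under thermodynamic control should funnel both epimers into the cyclohexanone with all three substituents equatorial, i.e. C10 methyl trans to the C9 silyloxy group.

Step 6
Reactants: 7 silyloxy ketone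
Product: 8 kinetic trimethylsilyl enol ether (C1=C6)
Conditions: LiN(iPr)2, Me3SiCl, THF, −78 °C
Reagents that add atoms: chlorotrimethylsilane, C[Si](C)(C)Cl
Why: Kinetic enolisation with in situ silylation should remove a proton from the unsubstituted α-methylene C6 and not from the methine C10, which fixes the site of the later carbon insertion and leaves C10 untouched.

Step 7
Reactants: 8 silyl enol ether
Product: 9 1-silyloxybicyclo[4.1.0]heptane
Conditions: Et2Zn, CH2I2, PhMe, 0 °C to rt
Reagents that add atoms: diiodomethane, ICI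
Why: Simmons–Smith cyclopropanation (Furukawa conditions) should occur at the electron-rich silyl enol ether in preference to the isopropenyl group and brings in C5 as the cyclopropane CH2; the configuration of the two new ring-fusion carbons is irrelevant because both are lost in step 8.

Step 8
Reactants: 9 1-silyloxybicyclo[4.1.0]heptane
Product: 11 cyclohept-2-enone, via 3-chlorocycloheptanone 10 (not isolated)
Conditions: FeCl3 (2.2 equiv), DMF, 0 °C to rt; then NaOAc, MeOH, 65 °C
Reagents that add atoms: iron trichloride, Cl[Fe](Cl)Cl (chlorine, present only in 10)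
Why: FeCl3 converts the silyloxycyclopropane into a cyclopropanolate of trivalent iron whose one-electron oxidation gives an alkoxy radical; β-scission of the C1–C6 bond shared by the three- and six-membered rings forms the C1 ketone and a secondary radical at C6, which takes chlorine from a second FeCl3 to give 10, and NaOAc then removes HCl (E1cB) to give the C5=C6 enone. The closest known reaction type is the Ito–Saegusa ring expansion of 1-silyloxybicyclo[n.1.0]alkanes. No ring is closed: the seven-membered ring arises because the bond common to the cyclohexane and the cyclopropane is cut, so that the inserted CH2 (C5) becomes a ring member between C1 and C6. No new stereocentre remains in 11 (the C6 chloride is eliminated) and C7, C9 and C10 are not touched. The step needs cleavage of the internal and not an external cyclopropane bond, which is secured by formation of the more stable secondary radical and by relief of bicyclic strain, while the site of insertion (C1–C6, not C1–C10) was fixed by the kinetic enolisation of step 6. The isopropenyl group and the silyl ether should survive because chlorine transfer from FeCl3 is faster than radical addition to the remote alkene.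

Step 9
Reactants: 11 cyclohept-2-enone
Product: 12 5α,6α-epoxy ketone
Conditions: H2O2 (30% aq.), NaOH, MeOH, 0 °C
Reagents that add atoms: hydrogen peroxide, OO
Why: Weitz–Scheffer epoxidation; hydroperoxide should add to C6 anti to the neighbouring C7 isopropenyl group, so the C6–O bond is α (trans to C7–C11), and the isolated isopropenyl alkene is inert to the nucleophilic oxidant.

Step 10
Reactants: 12 5α,6α-epoxy ketone
Product: 14 6α-hydroxy enal, via methyl enol ether 13 (not isolated)
Conditions: Ph3P(CH2OMe)Cl, t-BuOK, THF, 0 °C to rt; then oxalic acid, THF/H2O, rt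
Reagents that add atoms: (methoxymethyl)triphenylphosphonium chloride, COC[P+](c1ccccc1)(c1ccccc1)c1ccccc1.[Cl-]; water, O
Why: Wittig methoxymethylenation gives a 2-methoxyvinyl epoxide whose mild acid hydrolysis should proceed with vinylogous (E1cB-type) opening of the epoxide, delivering C2 as an aldehyde, the C1=C5 double bond and the C6 hydroxyl with unchanged α configuration.

Step 11
Reactants: 14 6α-hydroxy enal
Product: 15 1α,5α-epoxy aldehyde
Conditions: t-BuOOH (anhydrous), DBU, CH2Cl2, 0 °C
Reagents that add atoms: tert-butyl hydroperoxide, CC(C)(C)OO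
Why: Weitz–Scheffer epoxidation of the only electron-poor alkene should be steered to the α face by hydrogen bonding of the peroxide anion to the free allylic C6 hydroxyl (syn delivery, as in cyclic γ-hydroxy enones), which places the epoxide oxygen α at C1 and C5.

Step 12
Reactants: 15 1α,5α-epoxy aldehyde; 16 (E)-1-bromoprop-1-ene
Product: 18 epoxy allylic alcohol (both C2 epimers), via (E)-prop-1-enyllithium 17 (not isolated)
Conditions: 16, t-BuLi (2 equiv per 16), Et2O, −78 °C; then 15, THF, −78 °C; aq. NH4Cl
Reagents that add atoms: none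
Why: Bromine–lithium exchange with retention of the E geometry and 1,2-addition of the alkenyllithium to the aldehyde (one equivalent is consumed by the C6 hydroxyl) should leave the epoxide untouched at −78 °C; the carbinol configuration is irrelevant because it is oxidised in step 13.

Step 13
Reactants: 18 epoxy allylic alcohol
Product: 19 1α,5α-epoxy enone
Conditions: MnO2, CH2Cl2, rt
Reagents that add atoms: none
Why: Allylic oxidation with MnO2 should convert only the allylic carbinol at C2 into the ketone, leave the non-allylic C6 hydroxyl alone and merge both C2 epimers into one enone.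

Step 14
Reactants: 19 1α,5α-epoxy enone; 20 (R)-2-methylbutanoic acid
Product: 21 5β-ester 1α,6α-diol
Conditions: 20 (4 equiv), Cs2CO3 (0.3 equiv), DMF, 60 °C
Reagents that add atoms: none
Why: Carboxylate opening of an α,β-epoxy ketone (SN2, anti) should take place at the secondary C5 because C1 is quaternary and α to the carbonyl, giving inversion at C5 (ester β) and leaving the C1–O bond as the α tertiary alcohol, the same trans opening known for 16,17-epoxy-20-oxo steroids; the cis C6 hydroxyl cannot undergo Payne rearrangement.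

Step 15
Reactants: 21 5β-ester 1α,6α-diol
Product: 22 C12 allylic alcohol
Conditions: SeO2 (0.3 equiv), t-BuOOH, CH2Cl2, rt
Reagents that add atoms: selenium dioxide, O=[Se]=O; tert-butyl hydroperoxide, CC(C)(C)OO
Why: SeO2-catalysed allylic oxidation (ene reaction then [2,3]-sigmatropic shift) should hydroxylate the isopropenyl methyl group, the C7 methine being deactivated by the adjacent C6 carbinol and the crotonoyl alkene being electron-poor.

Step 16
Reactants: 22 C12 allylic alcohol
Product: 25 9-O-silyl lactone, via enal 23 (not isolated), via lactol 24 (not isolated)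
Conditions: MnO2 (excess), CH2Cl2, rt
Reagents that add atoms: none
Why: Oxidative lactonisation; MnO2 should oxidise the allylic alcohol to the enal, which closes with the C6 hydroxyl to the five-membered lactol that is oxidised further to the α-methylene-γ-butyrolactone, and since the C6–O bond is never broken the ring fusion stays trans.

Step 17
Reactants: 25 9-O-silyl lactone
Product: 26 CNP0331957.3 (target)
Conditions: HF·pyridine, THF/pyridine, 0 °C to rt
Reagents that add atoms: none
Why: Fluoride-mediated desilylation under buffered conditions should release the C9 hydroxyl without touching the lactone, the ester, the enone or the tertiary α-ketol.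

**Compound list**

1 | (S)-(+)-carvone, (5S)-2-methyl-5-(prop-1-en-2-yl)cyclohex-2-en-1-one | C1[C@@H](C(C)=C)CC=C(C)C1=O | starting material
2 | (1S,5S)-2-methyl-5-(prop-1-en-2-yl)cyclohex-2-en-1-ol (cis-carveol) | C1[C@@H](C(C)=C)CC=C(C)[C@H]1O | intermediate
3 | (1S,2S,4R,6R)-1-methyl-4-(prop-1-en-2-yl)-7-oxabicyclo[4.1.0]heptan-2-ol (epoxide cis to OH and isopropenyl) | C1[C@@H](C(C)=C)C[C@@H]2[C@@](C)(O2)[C@H]1O | intermediate
4 | (1R,4S,6R)-1-methyl-4-(prop-1-en-2-yl)-7-oxabicyclo[4.1.0]heptan-2-one | C1[C@@H](C(C)=C)C[C@@H]2[C@@](C)(O2)C1=O | intermediate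
5 | (3R,5S)-3-hydroxy-2-methyl-5-(prop-1-en-2-yl)cyclohexan-1-one, both C2 epimers | C1[C@@H](C(C)=C)C[C@@H](O)C(C)C1=O | intermediate
6 | (3R,5S)-3-[(tert-butyldimethylsilyl)oxy]-2-methyl-5-(prop-1-en-2-yl)cyclohexan-1-one, both C2 epimers | C1[C@@H](C(C)=C)C[C@@H](O[Si](C)(C)C(C)(C)C)C(C)C1=O | intermediate
7 | (2S,3R,5S)-3-[(tert-butyldimethylsilyl)oxy]-2-methyl-5-(prop-1-en-2-yl)cyclohexan-1-one | C1[C@@H](C(C)=C)C[C@@H](O[Si](C)(C)C(C)(C)C)[C@H](C)C1=O | intermediate
8 | 5-[(tert-butyldimethylsilyl)oxy]-6-methyl-3-(prop-1-en-2-yl)-1-(trimethylsilyloxy)cyclohex-1-ene, configurations as in 7 | C[Si](C)(C)OC1=C[C@@H](C(C)=C)C[C@@H](O[Si](C)(C)C(C)(C)C)[C@@H]1C | intermediate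
9 | 3-[(tert-butyldimethylsilyl)oxy]-2-methyl-5-(prop-1-en-2-yl)-1-(trimethylsilyloxy)bicyclo[4.1.0]heptane, cyclopropane on either face | C[Si](C)(C)OC12CC1[C@@H](C(C)=C)C[C@@H](O[Si](C)(C)C(C)(C)C)[C@@H]2C | intermediate
10 | 6-[(tert-butyldimethylsilyl)oxy]-3-chloro-7-methyl-4-(prop-1-en-2-yl)cycloheptan-1-one, chloride configuration undefined | O=C1CC(Cl)[C@@H](C(C)=C)C[C@@H](O[Si](C)(C)C(C)(C)C)[C@@H]1C | intermediate
11 | (4S,6R,7S)-6-[(tert-butyldimethylsilyl)oxy]-7-methyl-4-(prop-1-en-2-yl)cyclohept-2-en-1-one | O=C1C=C[C@@H](C(C)=C)C[C@@H](O[Si](C)(C)C(C)(C)C)[C@@H]1C | intermediate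
12 | 5α,6α-epoxide of 11 (epoxide trans to the isopropenyl group) | O=C1[C@@H]2O[C@@H]2[C@@H](C(C)=C)C[C@@H](O[Si](C)(C)C(C)(C)C)[C@@H]1C | intermediate
13 | 1-(methoxymethylidene) derivative of 12, E/Z mixture | COC=C1[C@@H]2O[C@@H]2[C@@H](C(C)=C)C[C@@H](O[Si](C)(C)C(C)(C)C)[C@@H]1C | intermediate
14 | 9β-[(tert-butyldimethylsilyl)oxy]-6α-hydroxy-10α-methyl-7β-(prop-1-en-2-yl)cyclohept-1(5)-ene-1-carbaldehyde | O=CC1=C[C@H](O)[C@@H](C(C)=C)C[C@@H](O[Si](C)(C)C(C)(C)C)[C@@H]1C | intermediate
15 | 1α,5α-epoxide of 14 (epoxy aldehyde, CHO on the β face) | O=C[C@@]12O[C@@H]1[C@H](O)[C@@H](C(C)=C)C[C@@H](O[Si](C)(C)C(C)(C)C)[C@@H]2C | intermediate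
16 | (E)-1-bromoprop-1-ene | C/C=C/Br | starting material
17 | (E)-prop-1-enyllithium | [Li]/C=C/C | intermediate
18 | 1α,5α-epoxy-6α-hydroxy (E)-but-2-en-1-ol adduct, both C2 epimers | C/C=C/C(O)[C@@]12O[C@@H]1[C@H](O)[C@@H](C(C)=C)C[C@@H](O[Si](C)(C)C(C)(C)C)[C@@H]2C | intermediate
19 | 1α,5α-epoxy-6α-hydroxy (E)-but-2-enoyl ketone | C/C=C/C(=O)[C@@]12O[C@@H]1[C@H](O)[C@@H](C(C)=C)C[C@@H](O[Si](C)(C)C(C)(C)C)[C@@H]2C | intermediate
20 | (R)-2-methylbutanoic acid | CC[C@@H](C)C(=O)O | starting material
21 | 5β-[(2R)-2-methylbutanoyloxy]-1α,6α-dihydroxy-1β-[(E)-but-2-enoyl]-9β-silyloxy-10α-methyl-7β-isopropenylcycloheptane | O[C@@H]1[C@@H](C(C)=C)C[C@@H](O[Si](C)(C)C(C)(C)C)[C@H](C)[C@@](O)(C(=O)/C=C/C)[C@H]1OC(=O)[C@H](C)CC | intermediate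
22 | as 21 with the isopropenyl methyl hydroxylated (3-hydroxyprop-1-en-2-yl at C7) | O[C@@H]1[C@@H](C(CO)=C)C[C@@H](O[Si](C)(C)C(C)(C)C)[C@H](C)[C@@](O)(C(=O)/C=C/C)[C@H]1OC(=O)[C@H](C)CC | intermediate
23 | as 21 with a 3-oxoprop-1-en-2-yl group at C7 (enal) | O[C@@H]1[C@@H](C(C=O)=C)C[C@@H](O[Si](C)(C)C(C)(C)C)[C@H](C)[C@@](O)(C(=O)/C=C/C)[C@H]1OC(=O)[C@H](C)CC | intermediate
24 | trans-fused α-methylene lactol (C12 hemiacetal, either configuration) | C=C1C(O)O[C@@H]2[C@@H]1C[C@@H](O[Si](C)(C)C(C)(C)C)[C@H](C)[C@@](O)(C(=O)/C=C/C)[C@H]2OC(=O)[C@H](C)CC | intermediate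
25 | 9-O-(tert-butyldimethylsilyl) ether of the target | C=C1C(=O)O[C@@H]2[C@@H]1C[C@@H](O[Si](C)(C)C(C)(C)C)[C@H](C)[C@@](O)(C(=O)/C=C/C)[C@H]2OC(=O)[C@H](C)CC | intermediate
26 | CNP0331957.3 | C=C1C(=O)O[C@@H]2[C@@H]1C[C@@H](O)[C@H](C)[C@@](O)(C(=O)/C=C/C)[C@H]2OC(=O)[C@H](C)CC | target

**Step count and risks**

Total step count: 17. Longest linear sequence: 17 steps (1 to 26).

Steps most likely to fail:

Step 11. The hydroxyl group may direct too weakly, so that the epoxide forms on the β face, or the base may isomerise the γ-hydroxy enal to a 1,4-dicarbonyl compound before epoxidation. The fallback sets out from 14 and changes to an electrophilic, metal-alkoxide-directed epoxidation at the alcohol oxidation level. Luche reduction (NaBH4, CeCl3·7H2O, MeOH) should give the allylic diol F1. Epoxidation with VO(acac)2 and t-BuOOH, in which the vanadium alkoxide of the ring hydroxyl delivers oxygen to its own α face of the now electron-rich alkene, should give the epoxy diol F2. Oxidation of the primary alcohol only (TEMPO, PhI(OAc)2) comes back to the route at 15.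

Step 14. Substitution at the hindered C5 may be too slow, or the new acyl group may migrate to the neighbouring C6 hydroxyl. The fallback sets out from 19 and separates epoxide opening from acylation. Acid-catalysed hydrolysis (HClO4 cat., THF/H2O; water attacks C5 from the β face) should give the triol F3. SeO2/t-BuOOH oxidation should give the allylic alcohol F4, and MnO2 should carry it through the enal F5 and the lactol F6 to the hydroxy lactone F7, in which C5–OH is the only secondary hydroxyl left. Steglich esterification with 20 (DCC, DMAP) comes back to the route at 25.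

Step 15. The allylic oxidation may attack the C7 methine instead of the methyl group, or run on to over-oxidised products. The fallback sets out from 21 and replaces the selenium ene reaction by an ene-type chlorination. HOCl generated from Ca(OCl)2 and CO2 (CH2Cl2/H2O) should give the allylic chloride F8. N-oxide oxidation (N-methylmorpholine N-oxide, MeCN, Kornblum type) should give the enal 23, which closes to the lactol 24, and MnO2 then comes back to the route at 25.

**Further compounds**

F1 | step 11 | allylic diol (C2 hydroxymethyl on C1=C5, 6α-OH) | OCC1=C[C@H](O)[C@@H](C(C)=C)C[C@@H](O[Si](C)(C)C(C)(C)C)[C@@H]1C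
F2 | step 11 | 1α,5α-epoxy diol | OC[C@@]12O[C@@H]1[C@H](O)[C@@H](C(C)=C)C[C@@H](O[Si](C)(C)C(C)(C)C)[C@@H]2C
F3 | step 14 | 1α,5β,6α-triol with isopropenyl group | O[C@@H]1[C@@H](C(C)=C)C[C@@H](O[Si](C)(C)C(C)(C)C)[C@H](C)[C@@](O)(C(=O)/C=C/C)[C@H]1O
F4 | step 14 | triol with 3-hydroxyprop-1-en-2-yl group at C7 | O[C@@H]1[C@@H](C(CO)=C)C[C@@H](O[Si](C)(C)C(C)(C)C)[C@H](C)[C@@](O)(C(=O)/C=C/C)[C@H]1O
F5 | step 14 | triol enal (3-oxoprop-1-en-2-yl at C7) | O[C@@H]1[C@@H](C(C=O)=C)C[C@@H](O[Si](C)(C)C(C)(C)C)[C@H](C)[C@@](O)(C(=O)/C=C/C)[C@H]1O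
F6 | step 14 | 5β-hydroxy lactol | C=C1C(O)O[C@@H]2[C@@H]1C[C@@H](O[Si](C)(C)C(C)(C)C)[C@H](C)[C@@](O)(C(=O)/C=C/C)[C@H]2O
F7 | step 14 | 5β-hydroxy α-methylene lactone | C=C1C(=O)O[C@@H]2[C@@H]1C[C@@H](O[Si](C)(C)C(C)(C)C)[C@H](C)[C@@](O)(C(=O)/C=C/C)[C@H]2O
F8 | step 15 | allylic chloride (3-chloroprop-1-en-2-yl at C7) | O[C@@H]1[C@@H](C(CCl)=C)C[C@@H](O[Si](C)(C)C(C)(C)C)[C@H](C)[C@@](O)(C(=O)/C=C/C)[C@H]1OC(=O)[C@H](C)CC
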